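## Retrosynthetic overview

(Shikimate numbering: C1 bears CO2Me, C2 is the vinylic CH, C3–C5 carry oxygen, C6 is CH2.)

1. Target 11 ⇒ vinyl epoxide 10 + acid 2: Pd(0)-catalysed opening at allylic C3 with net retention puts the second ester cis to the released 4-OH, so the 4-OH never needs protection.
2. 10 ⇒ dienoate 9 by epoxidation of the γ,δ-alkene anti to the C5 ester.
3. 9 ⇒ diazo carbinol 6 by a one-carbon ring expansion (1,2-shift of a ring C–C bond onto a vinyl cation, ended by hydride); this inserts C1 with its CO2Me and removes the ketone oxygen.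
4. 6 ⇒ enone ester 3 + methyl diazoacetate 4; 3 ⇒ (S)-4-hydroxycyclopentenone 1 + acid 2 (Mitsunobu, inversion gives the future 5R centre).
5. Ring order: cyclopentene (bought in 1) → cyclohexa-1,3-diene (step 3) → oxirane (step 4, opened in step 5).

Assumption: (S)-4-hydroxycyclopent-2-en-1-one, isomerically pure (E)-3-methylpent-2-enoic acid and methyl diazoacetate (as a solution) are taken as catalogue compounds.

## Route

Step 1
Reactants: 1 (S)-4-hydroxycyclopent-2-en-1-one; 2 (E)-3-methylpent-2-enoic acid
Product: 3 (1R)-4-oxocyclopent-2-en-1-yl (2E)-3-methylpent-2-enoate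
Conditions: PPh3, DIAD, THF, 0 °C → rt
Reagents that add atoms: none
Why: Mitsunobu esterification: the carboxylate displaces the PPh3/DIAD-activated secondary allylic alcohol by SN2, inverting the centre from S to R (the future C5 of the target), and because the acid reacts as an O-nucleophile and is never activated at its acyl carbon the E-enoate cannot scramble through a vinylketene or dienolate.

Step 2
Reactants: 3 (1R)-4-oxocyclopent-2-en-1-yl (2E)-3-methylpent-2-enoate; 4 methyl diazoacetate
Product: 6 methyl 2-diazo-2-[(4R)-1-hydroxy-4-{[(2E)-3-methylpent-2-enoyl]oxy}cyclopent-2-en-1-yl]acetate (C1 epimers), via lithio methyl diazoacetate 5 (not isolated)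
Conditions: 4 (1.2 equiv), LDA (1.15 equiv), THF, −78 °C, 15 min; then 3, −78 °C; sat. aq NH4Cl
Reagents that add atoms: none
Why: Aldol-type 1,2-addition of the preformed lithiated diazoacetate to the enone carbonyl, which at −78 °C is faster than deprotonation at C5 (the path to β-elimination of the ester); the new carbinol centre forms as an epimer mixture that does not matter because this carbon becomes sp2 in step 3, and the R centre is untouched.

Step 3
Reactants: 6 methyl 2-diazo-2-[(4R)-1-hydroxy-4-{[(2E)-3-methylpent-2-enoyl]oxy}cyclopent-2-en-1-yl]acetate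
Product: 9 methyl (5R)-5-{[(2E)-3-methylpent-2-enoyl]oxy}cyclohexa-1,3-diene-1-carboxylate, via alkenyldiazonium ion 7 (not isolated), via ring-expanded vinyl cation 8 (not isolated)
Conditions: BF3·OEt2 (1.5 equiv), Et3SiH (5 equiv), CH2Cl2, −78 → −20 °C
Reagents that add atoms: none
Why: Proposed new method: hydride-terminated vinyl-cation ring expansion, in which BF3 ionises the tertiary, allylic, diazo-stabilised C–OH bond of 6 to alkenyldiazonium ion 7, loss of N2 goes with a 1,2-shift of the sp3 ring carbon C5 (a better in-plane σ-donor than the vinylic C2, whose π-bond is orthogonal to the vacant orbital and cannot assist) onto the electron-poor exocyclic carbon to give the six-membered vinyl cation 8, and Et3SiH reduces 8 irreversibly at the cationic carbon (the future C2–H), so the former ketone oxygen is excised and the 1,3-dienoate forms directly with the acyloxy-bearing stereocentre untouched; the closest known reaction type is the Lewis-acid-induced vinyl-cation 1,2-shift ring expansion of β-hydroxy-α-diazo carbonyl compounds, where the ring-expanded cation has been captured by C–H insertion, arenes, nitriles or halide, and capture by a hydride donor (ionic hydrogenation) is the new element.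

Step 4
Reactants: 9 methyl (5R)-5-{[(2E)-3-methylpent-2-enoyl]oxy}cyclohexa-1,3-diene-1-carboxylate
Product: 10 methyl (1R,5R,6S)-5-{[(2E)-3-methylpent-2-enoyl]oxy}-7-oxabicyclo[4.1.0]hept-2-ene-3-carboxylate (the 3,4-epoxide trans to the C5 ester; 3R,4S,5R in shikimate numbering)
Conditions: mCPBA (1.2 equiv), CH2Cl2, 0 °C → rt
Reagents that add atoms: mCPBA (3-chloroperoxybenzoic acid), O=C(OO)c1cccc(Cl)c1
Why: Prilezhaev epoxidation: the peracid takes the γ,δ-alkene (C3=C4), the most electron-rich of the three C=C bonds since the other two are directly ester-conjugated, and approaches anti to the pseudo-axial C5 acyloxy group, which sets C3 (R) and C4 (S) with the oxirane trans to the C5 ester.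

Step 5
Reactants: 10 methyl (1R,5R,6S)-5-{[(2E)-3-methylpent-2-enoyl]oxy}-7-oxabicyclo[4.1.0]hept-2-ene-3-carboxylate; 2 (E)-3-methylpent-2-enoic acid
Product: 11 methyl (3R,4S,5R)-4-hydroxy-3,5-bis{[(2E)-3-methylpent-2-enoyl]oxy}cyclohex-1-ene-1-carboxylate
Conditions: Pd2(dba)3·CHCl3 (2.5 mol %), PPh3 (15 mol %), 2 (1.5 equiv), THF, 0 °C → rt
Reagents that add atoms: none
Why: Pd(0)-catalysed allylic substitution of a γ,δ-epoxy-α,β-unsaturated ester (Tsuji–Trost type): ionisation of the allylic C3–O bond anti to palladium and outer-sphere attack of the carboxylate on the allyl terminus remote from the ester (C3) are two inversions and so give net retention, placing the new ester cis to the released 4-OH while C4 and C5 are not touched and the acid again acts only as an O-nucleophile.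

## Compound list

1 | (S)-4-hydroxycyclopent-2-en-1-one | O=C1C=C[C@@H](O)C1 | starting material
2 | (E)-3-methylpent-2-enoic acid | CC/C(C)=C/C(=O)O | starting material
3 | (1R)-4-oxocyclopent-2-en-1-yl (2E)-3-methylpent-2-enoate | O=C1C=C[C@H](OC(=O)/C=C(\C)CC)C1 | intermediate
4 | methyl diazoacetate | COC(=O)C=[N+]=[N-] | starting material
5 | lithio methyl diazoacetate | COC(=O)C([Li])=[N+]=[N-] | intermediate
6 | methyl 2-diazo-2-[(4R)-1-hydroxy-4-{[(2E)-3-methylpent-2-enoyl]oxy}cyclopent-2-en-1-yl]acetate (C1 epimers) | COC(=O)C(=[N+]=[N-])C1(O)C=C[C@H](OC(=O)/C=C(\C)CC)C1 | intermediate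
7 | (methoxycarbonyl)[(4R)-4-{[(2E)-3-methylpent-2-enoyl]oxy}cyclopent-2-en-1-ylidene]methanediazonium ion | COC(=O)C([N+]#N)=C1C=C[C@H](OC(=O)/C=C(\C)CC)C1 | intermediate
8 | (4R)-2-(methoxycarbonyl)-4-{[(2E)-3-methylpent-2-enoyl]oxy}cyclohexa-1,5-dien-1-ylium (ring-expanded vinyl cation) | COC(=O)C1=[C+]C=C[C@H](OC(=O)/C=C(\C)CC)C1 | intermediate
9 | methyl (5R)-5-{[(2E)-3-methylpent-2-enoyl]oxy}cyclohexa-1,3-diene-1-carboxylate | COC(=O)C1=CC=C[C@H](OC(=O)/C=C(\C)CC)C1 | intermediate
10 | methyl (1R,5R,6S)-5-{[(2E)-3-methylpent-2-enoyl]oxy}-7-oxabicyclo[4.1.0]hept-2-ene-3-carboxylate | COC(=O)C1=C[C@H]2O[C@H]2[C@H](OC(=O)/C=C(\C)CC)C1 | intermediate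
11 | methyl (3R,4S,5R)-4-hydroxy-3,5-bis{[(2E)-3-methylpent-2-enoyl]oxy}cyclohex-1-ene-1-carboxylate | CC/C(C)=C/C(=O)O[C@@H]1C=C(C(=O)OC)C[C@@H](OC(=O)/C=C(\C)CC)[C@@H]1O | target

## Step count and risks

Total step count: 5. Longest linear sequence: 5 steps (1 → 3 → 6 → 9 → 10 → 11).

The three steps most likely to fail are steps 3, 4 and 5.

**Step 3 (the proposed new ring expansion).** It can fail in three ways: the silane may reduce the delocalised cation before N2 is lost; the vinylic carbon may migrate instead of the CH2; or the Lewis acid may strip the allylic ester from 9 to give methyl benzoate. The fallback uses known chemistry, sets out from 3 and comes back at 9; it therefore also spares the base-sensitive step 2. Enone 3 is homologated directly with methyl diazoacetate 4 under Lewis acid catalysis (BF3·OEt2, CH2Cl2, 0 °C; Tiffeneau–Demjanov-type insertion in which the saturated α-carbon migrates) to the β-keto ester methyl (5R)-5-{[(2E)-3-methylpent-2-enoyl]oxy}-2-oxocyclohex-3-ene-1-carboxylate F1. Its enol is triflated (NaH, PhNTf2, THF, 0 °C) to methyl (5R)-5-{[(2E)-3-methylpent-2-enoyl]oxy}-2-{[(trifluoromethyl)sulfonyl]oxy}cyclohexa-1,3-diene-1-carboxylate F2. The triflate is then reduced (Pd(OAc)2, PPh3, Et3SiH, DMF, rt) to 9.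

**Step 4 (epoxidation).** Facial selectivity next to an allylic ester may be only moderate, and the side-chain enoate competes weakly. The fallback sets out from 9 and comes back at 11. Catalytic OsO4 with NMO (acetone–water, 0 °C) dihydroxylates the γ,δ-alkene anti to the C5 ester, the established end-game of dienoate-based shikimate syntheses, and gives methyl (3R,4R,5R)-3,4-dihydroxy-5-{[(2E)-3-methylpent-2-enoyl]oxy}cyclohex-1-ene-1-carboxylate F3. The spatial arrangement is that of the target; the C4 descriptor differs only through CIP priorities. 1,1'-Carbonyldiimidazole (CH2Cl2, rt) closes the cis-diol to methyl (3R,4S,5R)-3,4-(carbonyldioxy)-5-{[(2E)-3-methylpent-2-enoyl]oxy}cyclohex-1-ene-1-carboxylate F4. Pd(0)/PPh3 with acid 2 (THF, rt) ionises the allylic C3–O bond with loss of CO2 and returns the carboxylate to C3 with net retention, giving 11.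

**Step 5 (Pd-catalysed opening).** Ionisation at a trisubstituted cyclic enoate may be slow, and the allyl-palladium intermediate can isomerise or eliminate towards aromatic products. The fallback sets out from 10 and comes back at 11 by two uncatalysed SN2 inversions. MgBr2·OEt2 (Et2O–THF, −20 °C) opens the oxirane at the allylic carbon with inversion to the trans-bromohydrin methyl (3S,4S,5R)-3-bromo-4-hydroxy-5-{[(2E)-3-methylpent-2-enoyl]oxy}cyclohex-1-ene-1-carboxylate F5. The allylic bromide is then displaced with inversion by caesium (E)-3-methylpent-2-enoate F6 (made from 2 and Cs2CO3; DMF, 0 °C → rt) to give 11.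

## Further compounds

F1 | step 3 | methyl (5R)-5-{[(2E)-3-methylpent-2-enoyl]oxy}-2-oxocyclohex-3-ene-1-carboxylate | COC(=O)C1C[C@@H](OC(=O)/C=C(\C)CC)C=CC1=O
F2 | step 3 | methyl (5R)-5-{[(2E)-3-methylpent-2-enoyl]oxy}-2-{[(trifluoromethyl)sulfonyl]oxy}cyclohexa-1,3-diene-1-carboxylate | COC(=O)C1=C(OS(=O)(=O)C(F)(F)F)C=C[C@H](OC(=O)/C=C(\C)CC)C1
F3 | step 4 | methyl (3R,4R,5R)-3,4-dihydroxy-5-{[(2E)-3-methylpent-2-enoyl]oxy}cyclohex-1-ene-1-carboxylate | COC(=O)C1=C[C@@H](O)[C@@H](O)[C@H](OC(=O)/C=C(\C)CC)C1
F4 | step 4 | methyl (3R,4S,5R)-3,4-(carbonyldioxy)-5-{[(2E)-3-methylpent-2-enoyl]oxy}cyclohex-1-ene-1-carboxylate | COC(=O)C1=C[C@H]2OC(=O)O[C@H]2[C@H](OC(=O)/C=C(\C)CC)C1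
F5 | step 5 | methyl (3S,4S,5R)-3-bromo-4-hydroxy-5-{[(2E)-3-methylpent-2-enoyl]oxy}cyclohex-1-ene-1-carboxylate | COC(=O)C1=C[C@H](Br)[C@@H](O)[C@H](OC(=O)/C=C(\C)CC)C1
F6 | step 5 | caesium (E)-3-methylpent-2-enoate | CC/C(C)=C/C(=O)[O-].[Cs+]
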